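Cryptomerin A is disconnected at C3–C4 of the pyranone (ring C) of its apigenin half. The C4–C3–C2 chain of that ring links the symmetric phloroglucinol ring A (at C4) to the para-phenylene ring (at C2) at the 1,3-diketone oxidation level, exactly what a 3,5-diarylisoxazole stores. One [3+2] cycloaddition of 2,4,6-tris(benzyloxy)benzonitrile oxide to a terminal aryl alkyne forms C3–C4 plus a temporary O–C2 bond; hydrogenolysis and aqueous acid later turn the isoxazole into the pyranone. The alkyne precursor is the finished, benzyl-protected methoxyflavone half, 5,7-bis(benzyloxy)-4'-methoxyflavone bearing a 4-ethynylphenoxy group at C6, so the diaryl ether is in place before the halves are joined.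

Key step: step 10

Remark on the chemistry: ring A of the methoxyflavone half carries four oxygens (O1, O5, O6, O7), one more than phloroacetophenone provides, so O6 is introduced by para-hydroxylation of the acetophenone and the phenol used for ether formation is 5,7-bis(benzyloxy)-6-hydroxy-4'-methoxyflavone; the di-ortho-substituted nitrile oxide is assumed to be isolable and is made with a non-halogenating oxidant.

Step 1
Reactants: 1 2',4',6'-trihydroxyacetophenone
Product: 2 1-[2,4-bis(benzyloxy)-6-hydroxyphenyl]ethanone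
Conditions: BnBr (2.1 equiv), K2CO3, DMF, 0 °C → rt
Reagents that add atoms: benzyl bromide, BrCc1ccccc1
Why: Williamson etherification under mild carbonate conditions should alkylate the para hydroxyl and one ortho hydroxyl, while the remaining ortho hydroxyl is held in a hydrogen bond to the acetyl carbonyl and stays free.

Step 2
Reactants: 2 1-[2,4-bis(benzyloxy)-6-hydroxyphenyl]ethanone
Product: 4 1-[2,4-bis(benzyloxy)-3,6-dihydroxyphenyl]ethanone, via potassium aryl sulfate 3 (not isolated)
Conditions: K2S2O8, aq NaOH, pyridine, 0 °C → rt; then aq HCl (pH 1), 80 °C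
Reagents that add atoms: potassium peroxodisulfate, [K+].[K+].[O-]S(=O)(=O)OOS(=O)(=O)[O-]
Why: In the Elbs persulfate oxidation the phenolate attacks a peroxide oxygen of peroxodisulfate through the carbon para to the phenol oxygen (the position between the two benzyloxy groups), and the aryl sulfate formed is hydrolysed by dilute acid that leaves benzyl aryl ethers intact, which installs the future O6.

Step 3
Reactants: 4 1-[2,4-bis(benzyloxy)-3,6-dihydroxyphenyl]ethanone; 5 4-methoxybenzoyl chloride
Product: 6 1-[2,4-bis(benzyloxy)-3,6-dihydroxyphenyl]-3-(4-methoxyphenyl)propane-1,3-dione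
Conditions: LiN(SiMe3)2 (4.2 equiv), THF, −78 → −10 °C; then 5 (1.0 equiv), −78 °C → rt; aq HCl quench
Reagents that add atoms: none
Why: Claisen-type C-aroylation of the lithium polyanion (two phenoxides plus the methyl ketone enolate), a one-flask form of the Baker–Venkataraman acyl transfer, should give the 1,3-diketone directly because the enolate carbon is far more nucleophilic than the phenoxide flanked by two benzyloxy groups and the extra equivalent of base stores the product as its enolate.

Step 4
Reactants: 6 1-[2,4-bis(benzyloxy)-3,6-dihydroxyphenyl]-3-(4-methoxyphenyl)propane-1,3-dione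
Product: 7 5,7-bis(benzyloxy)-6-hydroxy-2-(4-methoxyphenyl)-4H-chromen-4-one
Conditions: NaOAc, AcOH, 100 °C, argon
Reagents that add atoms: none
Why: Cyclodehydration of the ortho-hydroxyaryl 1,3-diketone (the closing stage of a Baker–Venkataraman flavone synthesis) should close the pyranone through the only phenol ortho to the acyl group, and buffered acetic acid spares the benzyl ethers.

Step 5
Reactants: 7 5,7-bis(benzyloxy)-6-hydroxy-2-(4-methoxyphenyl)-4H-chromen-4-one; 8 4-fluorobenzaldehyde
Product: 9 4-{[5,7-bis(benzyloxy)-2-(4-methoxyphenyl)-4-oxo-4H-chromen-6-yl]oxy}benzaldehyde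
Conditions: K2CO3, DMF, 100 °C
Reagents that add atoms: none
Why: Nucleophilic aromatic substitution (addition–elimination through a Meisenheimer adduct) of the fluoride para to the formyl group by the electron-rich C6 phenoxide should proceed as it does for 2,6-dialkoxyphenols, despite the two flanking ethers.

Step 6
Reactants: 9 4-{[5,7-bis(benzyloxy)-2-(4-methoxyphenyl)-4-oxo-4H-chromen-6-yl]oxy}benzaldehyde
Product: 10 5,7-bis(benzyloxy)-6-(4-ethynylphenoxy)-2-(4-methoxyphenyl)-4H-chromen-4-one
Conditions: dimethyl (1-diazo-2-oxopropyl)phosphonate, K2CO3, MeOH/THF, 0 °C → rt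
Reagents that add atoms: dimethyl (1-diazo-2-oxopropyl)phosphonate (Bestmann–Ohira reagent), COP(=O)(OC)C(=[N+]=[N-])C(C)=O
Why: In the Ohira–Bestmann homologation the diazomethylphosphonate anion released by methanolysis adds to the aldehyde, eliminates phosphate to a diazoalkene and loses N2 with a 1,2-hydrogen shift to give the terminal alkyne, under conditions that the flavone and the ethers tolerate.

Step 7
Reactants: 11 2,4,6-trihydroxybenzaldehyde
Product: 12 2,4,6-tris(benzyloxy)benzaldehyde
Conditions: BnBr (3.5 equiv), K2CO3, DMF, 70 °C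
Reagents that add atoms: benzyl bromide, BrCc1ccccc1
Why: Exhaustive Williamson etherification should succeed because the excess of benzyl bromide and the higher temperature overcome the hydrogen bonding of the ortho hydroxyls to the formyl group.

Step 8
Reactants: 12 2,4,6-tris(benzyloxy)benzaldehyde
Product: 13 (E)-2,4,6-tris(benzyloxy)benzaldehyde oxime
Conditions: NH2OH·HCl, NaOAc, EtOH/THF, 60 °C
Reagents that add atoms: hydroxylamine hydrochloride, NO.Cl
Why: Condensation of the aldehyde with hydroxylamine should give the aldoxime as the E isomer, the hydroxyl avoiding the di-ortho-substituted aryl group.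

Step 9
Reactants: 13 (E)-2,4,6-tris(benzyloxy)benzaldehyde oxime
Product: 14 2,4,6-tris(benzyloxy)benzonitrile oxide
Conditions: PhI(OAc)2, TFA (cat.), MeOH/CH2Cl2, 0 °C
Reagents that add atoms: none
Why: Oxidative dehydrogenation of the aldoxime by the hypervalent iodine reagent (ligand exchange at iodine, then loss of iodobenzene and acetic acid) should give the nitrile oxide without a halogenating agent that could attack the activated ring, and the two ortho benzyloxy groups block dimerisation so that it can be isolated like mesitonitrile oxide.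

Step 10
Reactants: 10 5,7-bis(benzyloxy)-6-(4-ethynylphenoxy)-2-(4-methoxyphenyl)-4H-chromen-4-one; 14 2,4,6-tris(benzyloxy)benzonitrile oxide
Product: 15 5,7-bis(benzyloxy)-2-(4-methoxyphenyl)-6-(4-{3-[2,4,6-tris(benzyloxy)phenyl]isoxazol-5-yl}phenoxy)-4H-chromen-4-one
Conditions: 14 (1.5 equiv), toluene, 80 °C
Reagents that add atoms: none
Why: The nitrile oxide should add across the terminal alkyne in a concerted, asynchronous Huisgen 1,3-dipolar cycloaddition in which the dipole carbon (future C4 of ring C of the apigenin half) bonds to the terminal alkyne carbon (future C3) while the dipole oxygen bonds to the internal carbon (future C2). The closest known reaction type is the thermal addition of isolable di-ortho-substituted aryl nitrile oxides such as mesitonitrile oxide to arylacetylenes, which gives 3,5-diarylisoxazoles. The isoxazole ring is closed by intermolecular [3+2] cycloaddition, its C–C and C–O ring bonds forming in the same step from the 4π dipole and one alkyne π bond, so no exo or endo cyclisation question arises. No stereocenter is created, the product being a planar aromatic heterocycle. The step needs 3,5- over 3,4-regioselectivity, secured by the terminal alkyne (the aryl-bearing dipole carbon goes to the unsubstituted terminus, where hindrance is least and the alkyne HOMO coefficient largest), and chemoselectivity for the alkyne over the chromone C2–C3 double bond, secured because that trisubstituted, conjugated and hindered alkene is a poor dipolarophile and no free OH or NH is present to add to the dipole. Dimerisation to the furoxan is suppressed by the two flanking benzyloxy groups, and the temperature stays below that at which hindered nitrile oxides rearrange to isocyanates.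

Step 11
Reactants: 15 5,7-bis(benzyloxy)-2-(4-methoxyphenyl)-6-(4-{3-[2,4,6-tris(benzyloxy)phenyl]isoxazol-5-yl}phenoxy)-4H-chromen-4-one
Product: 16 (Z)-3-amino-1-(4-{[5,7-dihydroxy-2-(4-methoxyphenyl)-4-oxo-4H-chromen-6-yl]oxy}phenyl)-3-(2,4,6-trihydroxyphenyl)prop-2-en-1-one
Conditions: H2 (1 atm), Pd/C, THF/MeOH, rt
Reagents that add atoms: none
Why: Catalytic hydrogenolysis should cleave the five benzyl aryl ethers and the weak isoxazole N–O bond to leave the Z-configured beta-enaminoketone (geometry fixed by the N–H···O=C hydrogen bond), a vinylogous amide that resists further reduction, while the chromone double bond and the diaryl ether are not attacked at one atmosphere.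

Step 12
Reactants: 16 (Z)-3-amino-1-(4-{[5,7-dihydroxy-2-(4-methoxyphenyl)-4-oxo-4H-chromen-6-yl]oxy}phenyl)-3-(2,4,6-trihydroxyphenyl)prop-2-en-1-one
Product: 18 cryptomerin A, via 4-aminoflavylium chloride 17 (not isolated)
Conditions: 2 M aq HCl, EtOH, 80 °C
Reagents that add atoms: water, O
Why: In this acid-promoted cyclocondensation an ortho phenol of the phloroglucinol ring should add to the protonated C2 carbonyl in a six-membered closure, water carrying the former isoxazole oxygen is lost to give the 4-aminoflavylium ion, and hydrolysis of its C4–N bond releases ammonia and the pyranone carbonyl, either ortho hydroxyl giving the same product because the ring is symmetric.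

Compound list
1 | 2',4',6'-trihydroxyacetophenone | CC(=O)c1c(O)cc(O)cc1O | starting material
2 | 1-[2,4-bis(benzyloxy)-6-hydroxyphenyl]ethanone | CC(=O)c1c(O)cc(OCc2ccccc2)cc1OCc1ccccc1 | intermediate
3 | potassium 3-acetyl-2,6-bis(benzyloxy)-4-hydroxyphenyl sulfate | CC(=O)c1c(O)cc(OCc2ccccc2)c(OS(=O)(=O)[O-])c1OCc1ccccc1.[K+] | intermediate
4 | 1-[2,4-bis(benzyloxy)-3,6-dihydroxyphenyl]ethanone | CC(=O)c1c(O)cc(OCc2ccccc2)c(O)c1OCc1ccccc1 | intermediate
5 | 4-methoxybenzoyl chloride | COc1ccc(cc1)C(Cl)=O | starting material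
6 | 1-[2,4-bis(benzyloxy)-3,6-dihydroxyphenyl]-3-(4-methoxyphenyl)propane-1,3-dione | COc1ccc(cc1)C(=O)CC(=O)c1c(O)cc(OCc2ccccc2)c(O)c1OCc1ccccc1 | intermediate
7 | 5,7-bis(benzyloxy)-6-hydroxy-2-(4-methoxyphenyl)-4H-chromen-4-one | COc1ccc(cc1)-c1cc(=O)c2c(OCc3ccccc3)c(O)c(OCc3ccccc3)cc2o1 | intermediate
8 | 4-fluorobenzaldehyde | O=Cc1ccc(F)cc1 | starting material
9 | 4-{[5,7-bis(benzyloxy)-2-(4-methoxyphenyl)-4-oxo-4H-chromen-6-yl]oxy}benzaldehyde | COc1ccc(cc1)-c1cc(=O)c2c(OCc3ccccc3)c(Oc3ccc(C=O)cc3)c(OCc3ccccc3)cc2o1 | intermediate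
10 | 5,7-bis(benzyloxy)-6-(4-ethynylphenoxy)-2-(4-methoxyphenyl)-4H-chromen-4-one | C#Cc1ccc(Oc2c(OCc3ccccc3)cc3oc(-c4ccc(OC)cc4)cc(=O)c3c2OCc2ccccc2)cc1 | intermediate
11 | 2,4,6-trihydroxybenzaldehyde | O=Cc1c(O)cc(O)cc1O | starting material
12 | 2,4,6-tris(benzyloxy)benzaldehyde | O=Cc1c(OCc2ccccc2)cc(OCc2ccccc2)cc1OCc1ccccc1 | intermediate
13 | (E)-2,4,6-tris(benzyloxy)benzaldehyde oxime | O/N=C/c1c(OCc2ccccc2)cc(OCc2ccccc2)cc1OCc1ccccc1 | intermediate
14 | 2,4,6-tris(benzyloxy)benzonitrile oxide | [O-][N+]#Cc1c(OCc2ccccc2)cc(OCc2ccccc2)cc1OCc1ccccc1 | intermediate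
15 | 5,7-bis(benzyloxy)-2-(4-methoxyphenyl)-6-(4-{3-[2,4,6-tris(benzyloxy)phenyl]isoxazol-5-yl}phenoxy)-4H-chromen-4-one | c1c(-c2ccc(Oc3c(OCc4ccccc4)cc4oc(-c5ccc(OC)cc5)cc(=O)c4c3OCc3ccccc3)cc2)onc1-c1c(OCc2ccccc2)cc(OCc2ccccc2)cc1OCc1ccccc1 | intermediate
16 | (Z)-3-amino-1-(4-{[5,7-dihydroxy-2-(4-methoxyphenyl)-4-oxo-4H-chromen-6-yl]oxy}phenyl)-3-(2,4,6-trihydroxyphenyl)prop-2-en-1-one | N/C(=C\C(=O)c1ccc(Oc2c(O)cc3oc(-c4ccc(OC)cc4)cc(=O)c3c2O)cc1)c1c(O)cc(O)cc1O | intermediate
17 | 4-amino-2-(4-{[5,7-dihydroxy-2-(4-methoxyphenyl)-4-oxo-4H-chromen-6-yl]oxy}phenyl)-5,7-dihydroxychromenylium chloride | Nc1cc(-c2ccc(Oc3c(O)cc4oc(-c5ccc(OC)cc5)cc(=O)c4c3O)cc2)[o+]c2cc(O)cc(O)c12.[Cl-] | intermediate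
18 | cryptomerin A, 5,7-dihydroxy-6-[4-(5,7-dihydroxy-4-oxo-4H-chromen-2-yl)phenoxy]-2-(4-methoxyphenyl)-4H-chromen-4-one | COc1ccc(-c2cc(=O)c3c(O)c(Oc4ccc(-c5cc(=O)c6c(O)cc(O)cc6o5)cc4)c(O)cc3o2)cc1 | target

Total step count: 12. Longest linear sequence: 9 (steps 1 to 6, then 10, 11 and 12).

Steps most likely to fail

Step 10. The doubly ortho-flanked, electron-rich dipole may add to the unactivated aryl alkyne too slowly, so that thermal rearrangement of the nitrile oxide to the isocyanate overtakes cycloaddition. The fallback abandons the dipole and builds ring C of the apigenin half by a Baker–Venkataraman sequence. It sets out from aldehyde 9 and uses acetophenone 2. Oxidation of 9 with NaClO2, NaH2PO4 and 2-methyl-2-butene in t-BuOH/THF/water should give 4-{[5,7-bis(benzyloxy)-2-(4-methoxyphenyl)-4-oxo-4H-chromen-6-yl]oxy}benzoic acid F1. Carbodiimide esterification (EDC·HCl, DMAP, CH2Cl2) with the phenol of 2 should give 2-acetyl-3,5-bis(benzyloxy)phenyl 4-{[5,7-bis(benzyloxy)-2-(4-methoxyphenyl)-4-oxo-4H-chromen-6-yl]oxy}benzoate F2. KOt-Bu in THF should transfer the acyl group to carbon and give 1-[2,4-bis(benzyloxy)-6-hydroxyphenyl]-3-(4-{[5,7-bis(benzyloxy)-2-(4-methoxyphenyl)-4-oxo-4H-chromen-6-yl]oxy}phenyl)propane-1,3-dione F3. NaOAc in AcOH at 100 °C should close it to 5,7-bis(benzyloxy)-6-{4-[5,7-bis(benzyloxy)-4-oxo-4H-chromen-2-yl]phenoxy}-2-(4-methoxyphenyl)-4H-chromen-4-one F4. Hydrogenolysis (H2, Pd/C, THF/MeOH) then returns to the route at target 18.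

Step 11. N–O hydrogenolysis may stall once the phenols are free and the substrate binds the catalyst, or prolonged exposure may saturate the chromone C2–C3 double bond. The fallback separates the two reductive tasks and uses no hydrogen. It sets out from isoxazole 15. Mo(CO)6 in MeCN/water at 80 °C should cleave only the N–O bond and give (Z)-3-amino-1-(4-{[5,7-bis(benzyloxy)-2-(4-methoxyphenyl)-4-oxo-4H-chromen-6-yl]oxy}phenyl)-3-[2,4,6-tris(benzyloxy)phenyl]prop-2-en-1-one F5. BCl3 with pentamethylbenzene in CH2Cl2 at −78 °C should then remove the five benzyl groups without touching the methyl ether, which returns to the route at enaminoketone 16 for step 12.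

Step 2. The persulfate oxidation may proceed with low conversion and with oxidative degradation of the electron-rich phenolate. The fallback passes through the quinone oxidation level instead and sets out from phenol 2. PhI(OCOCF3)2 in MeCN/water at 0 °C should oxidise the para-unsubstituted phenol to 2-acetyl-3,5-bis(benzyloxy)-1,4-benzoquinone F6. Reduction with Na2S2O4 in EtOAc/water should return to the route at hydroquinone 4.

Further compounds
F1 | step 10 | 4-{[5,7-bis(benzyloxy)-2-(4-methoxyphenyl)-4-oxo-4H-chromen-6-yl]oxy}benzoic acid | COc1ccc(cc1)-c1cc(=O)c2c(OCc3ccccc3)c(Oc3ccc(cc3)C(=O)O)c(OCc3ccccc3)cc2o1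
F2 | step 10 | 2-acetyl-3,5-bis(benzyloxy)phenyl 4-{[5,7-bis(benzyloxy)-2-(4-methoxyphenyl)-4-oxo-4H-chromen-6-yl]oxy}benzoate | CC(=O)c1c(OC(=O)c2ccc(Oc3c(OCc4ccccc4)cc4oc(-c5ccc(OC)cc5)cc(=O)c4c3OCc3ccccc3)cc2)cc(OCc2ccccc2)cc1OCc1ccccc1
F3 | step 10 | 1-[2,4-bis(benzyloxy)-6-hydroxyphenyl]-3-(4-{[5,7-bis(benzyloxy)-2-(4-methoxyphenyl)-4-oxo-4H-chromen-6-yl]oxy}phenyl)propane-1,3-dione | O=C(CC(=O)c1ccc(Oc2c(OCc3ccccc3)cc3oc(-c4ccc(OC)cc4)cc(=O)c3c2OCc2ccccc2)cc1)c1c(O)cc(OCc2ccccc2)cc1OCc1ccccc1
F4 | step 10 | 5,7-bis(benzyloxy)-6-{4-[5,7-bis(benzyloxy)-4-oxo-4H-chromen-2-yl]phenoxy}-2-(4-methoxyphenyl)-4H-chromen-4-one | COc1ccc(cc1)-c1cc(=O)c2c(OCc3ccccc3)c(Oc3ccc(cc3)-c3cc(=O)c4c(OCc5ccccc5)cc(OCc5ccccc5)cc4o3)c(OCc3ccccc3)cc2o1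
F5 | step 11 | (Z)-3-amino-1-(4-{[5,7-bis(benzyloxy)-2-(4-methoxyphenyl)-4-oxo-4H-chromen-6-yl]oxy}phenyl)-3-[2,4,6-tris(benzyloxy)phenyl]prop-2-en-1-one | N/C(=C\C(=O)c1ccc(Oc2c(OCc3ccccc3)cc3oc(-c4ccc(OC)cc4)cc(=O)c3c2OCc2ccccc2)cc1)c1c(OCc2ccccc2)cc(OCc2ccccc2)cc1OCc1ccccc1
F6 | step 2 | 2-acetyl-3,5-bis(benzyloxy)-1,4-benzoquinone | CC(=O)C1=C(OCc2ccccc2)C(=O)C(OCc2ccccc2)=CC1=O
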